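**Retrosynthetic overview**
1. Target 16 ⇐ keto diacetate 15 (C=O → C=CH2). 15 ⇐ two bicyclic halves joined at the central CH2–CH2 bond by radical conjugate addition of alkylborane 13 (from alkene 12) to α-methylene ketone 10.
2. Both halves come from the same enone 10: 12 ⇐ 10 by face-selective methyl addition and acetylation, so no protecting group is needed.
3. 10 ⇐ acyclic bis-epoxy vinyl ketone 5 by one cationic cascade (oxepane ring first, then the cyclohexanone ring) ended by a masked enone α-carbon, followed by sulfoxide elimination.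
4. 5 ⇐ triene amide 3 by organocatalytic Shi double epoxidation, which sets all absolute stereochemistry; 3 ⇐ geranyl bromide + N-methoxy-N-methylacetamide.

Assumption: operations run in one flask count as one step; the L-fructose-derived enantiomer of the Shi ketone is a purchased catalyst; ring atoms are numbered as in 1-benzoxepine (O1, C2–C5, C5a, C6–C9, C9a).

**Step 1**
Reactants: 1 geranyl bromide; 2 N-methoxy-N-methylacetamide
Product: 3 (4E)-N-methoxy-N,5,9-trimethyldeca-4,8-dienamide
Conditions: LDA, THF, −78 °C; then 1, −78 → −20 °C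
Reagents that add atoms: none
Why: Enolate alkylation: the kinetic lithium enolate of the Weinreb acetamide displaces the primary allylic bromide (SN2) with the E-olefin untouched, and no stereocentre is formed.

**Step 2**
Reactants: 3 (4E)-N-methoxy-N,5,9-trimethyldeca-4,8-dienamide
Product: 4 3-[(2S,3S)-3-{2-[(2S)-3,3-dimethyloxiran-2-yl]ethyl}-3-methyloxiran-2-yl]-N-methoxy-N-methylpropanamide
Conditions: ent-Shi ketone (L-fructose-derived, 0.3 equiv), Oxone, K2CO3, Bu4NHSO4, MeCN/DMM/aq. borate–EDTA buffer (pH 10.5), 0 °C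
Reagents that add atoms: potassium peroxymonosulfate (Oxone), [K+].[O-]S(=O)(=O)OO
Why: Shi asymmetric epoxidation: the chiral dioxirane formed from the ketone catalyst epoxidises both electron-rich trisubstituted olefins through the spiro transition state, setting the first three stereocentres (S at the terminal epoxide, S,S at the internal one); the minor enantiomer is diverted into a separable diastereomer (Horeau effect) and the amide is inert.

**Step 3**
Reactants: 4 bis-epoxy Weinreb amide
Product: 5 5-[(2S,3S)-3-{2-[(2S)-3,3-dimethyloxiran-2-yl]ethyl}-3-methyloxiran-2-yl]pent-1-en-3-one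
Conditions: CH2=CHMgBr (1.5 equiv), THF, −78 → −30 °C; AcOH, −78 °C; aq. NH4Cl
Reagents that add atoms: vinylmagnesium bromide, C=C[Mg]Br
Why: Weinreb ketone synthesis: the chelated tetrahedral intermediate prevents over-addition, trisubstituted epoxides do not react with the Grignard reagent at low temperature, and the cold acidic quench stops the released amine from adding to the enone; no stereocentre changes.

**Step 4**
Reactants: 5 bis-epoxy vinyl ketone
Product: 8 (3S,5aS,6S,9aS)-3-hydroxy-2,2,5a-trimethyl-6-[(phenylsulfanyl)methyl]octahydro-1-benzoxepin-7(2H)-one, via silyl enol ether 6 (not isolated), via TMS ether 7 (not isolated)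
Conditions: PhSSiMe3 (1.05 equiv), Bu4N[Ph3SiF2] (2 mol %), CH2Cl2, −40 → 0 °C; then DTBMP (3 equiv), TMSOTf (1.3 equiv), CH2Cl2 (0.01 M), −78 °C; aq. NaHCO3; then citric acid, MeOH, 23 °C
Reagents that add atoms: (phenylsulfanyl)trimethylsilane, C[Si](C)(C)Sc1ccccc1
Why: Proposed new method: fluoride-initiated conjugate addition of PhS–SiMe3 turns the vinyl ketone into the (Z)-β-phenylthio silyl enol ether 6, a masked enone α-anion of the Morita–Baylis–Hillman type; TMSOTf then silylates the terminal epoxide, the neighbouring epoxide oxygen opens it at the tertiary carbon to give an oxepane-fused epoxonium ion, and the enol ether carbon attacks the tertiary epoxonium carbon anti to the C–O bond through a chair-like transition state (inversion there gives the trans ring fusion 5aS/9aS, C-3 keeps its epoxide configuration, CH2SPh ends equatorial); the closest known reactions are the enol-silane-terminated tandem oxa-/carbacyclisation of bis-epoxides and the thiosilane Michael/Mukaiyama sequence with acetals, whereas ending an epoxide cascade at an enone α-carbon has not been shown.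

**Step 5**
Reactants: 8 hydroxy β-(phenylthio)methyl ketone
Product: 10 (3S,5aS,9aS)-3-hydroxy-2,2,5a-trimethyl-6-methylideneoctahydro-1-benzoxepin-7(2H)-one, via sulfoxide 9 (not isolated)
Conditions: mCPBA (1.0 equiv), CH2Cl2, −78 °C; then Et3N, PhMe, 60 °C
Reagents that add atoms: none
Why: Sulfide oxidation followed by thermal sulfoxide syn-elimination: the only β-hydrogen is the acidified one at C-6, so the exocyclic enone forms regiospecifically; the C-6 stereocentre is deliberately erased and the others are untouched.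

**Step 6**
Reactants: 10 α-methylene ketone
Product: 12 (3S,5aS,7R,9aS)-2,2,5a,7-tetramethyl-6-methylidenedecahydro-1-benzoxepine-3,7-diyl diacetate, via dialkoxide 11 (not isolated)
Conditions: MeLi (3.2 equiv), CeCl3, THF, −78 °C; then Ac2O (8 equiv), DMAP, −78 → 40 °C
Reagents that add atoms: methyllithium, [Li]C; acetic anhydride, CC(=O)OC(C)=O
Why: Organocerium (Imamoto) 1,2-addition: the axial face of the carbonyl is blocked by the 1,3-diaxial 5a-methyl group, so methyl enters equatorially and the new tertiary oxygen is axial, cis to that methyl (7R); both alkoxides are then O-acylated in the same flask.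

**Step 7**
Reactants: 12 diacetate alkene; 10 α-methylene ketone (1.5 equiv)
Product: 15 (3S,5aS,6S,7R,9aS)-6-{2-[(3S,5aS,6S,9aS)-3-hydroxy-2,2,5a-trimethyl-7-oxodecahydro-1-benzoxepin-6-yl]ethyl}-2,2,5a,7-tetramethyldecahydro-1-benzoxepine-3,7-diyl diacetate, via alkylborane 13 (not isolated), via boron enolate 14 (not isolated)
Conditions: 12, catecholborane (3 equiv), Me2NCOMe (0.2 equiv), CH2Cl2, 40 °C; t-BuOH; then 10, DMPU, air (O2), 0 → 23 °C; aq. NH4Cl; SiO2/Et3N
Reagents that add atoms: none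
Why: Anti-Markovnikov hydroboration delivers H to C-6 of 12 from the face opposite the two flanking axial groups (5a-Me, 7-OAc), making CH2B equatorial (6S); the oxygen-initiated organoborane radical chain (Brown/Renaud conjugate addition) then adds the primary radical to the unhindered CH2 terminus of enone 10, and protonation/equilibration of the boron enolate places the new chain equatorial on the ketone half (6S).

**Step 8**
Reactants: 15 keto diacetate
Product: 16 (3S,5aS,6S,7R,9aS)-6-{2-[(3S,5aS,6R,9aS)-3-hydroxy-2,2,5a-trimethyl-7-methylidenedecahydro-1-benzoxepin-6-yl]ethyl}-2,2,5a,7-tetramethyldecahydro-1-benzoxepine-3,7-diyl diacetate (target)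
Conditions: Zn, CH2Br2, TiCl4 (pre-formed Lombardo reagent), THF/CH2Cl2, 0 → 23 °C
Reagents that add atoms: dibromomethane, BrCBr
Why: Takai–Lombardo methylenation: the non-basic zinc/titanium gem-dimetallic reagent converts the hindered ketone into the exocyclic methylene without epimerising the adjacent C-6 centre, leaving the acetates and the free hydroxyl alone (the descriptor at C-6 changes from S to R only through CIP priorities).

**Compound list**
1 | geranyl bromide, (2E)-1-bromo-3,7-dimethylocta-2,6-diene | CC(C)=CCC/C(C)=C/CBr | starting material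
2 | N-methoxy-N-methylacetamide | CC(=O)N(C)OC | starting material
3 | (4E)-N-methoxy-N,5,9-trimethyldeca-4,8-dienamide | CON(C)C(=O)CC/C=C(\C)CCC=C(C)C | intermediate
4 | 3-[(2S,3S)-3-{2-[(2S)-3,3-dimethyloxiran-2-yl]ethyl}-3-methyloxiran-2-yl]-N-methoxy-N-methylpropanamide | CON(C)C(=O)CC[C@@H]1O[C@@]1(C)CC[C@@H]1OC1(C)C | intermediate
5 | 5-[(2S,3S)-3-{2-[(2S)-3,3-dimethyloxiran-2-yl]ethyl}-3-methyloxiran-2-yl]pent-1-en-3-one | C=CC(=O)CC[C@@H]1O[C@@]1(C)CC[C@@H]1OC1(C)C | intermediate
6 | (2Z)-3-trimethylsilyloxy-1-(phenylsulfanyl)pent-2-ene carrying the (2S,3S)/(2S) bis-epoxide chain of 5 at C-5 (Z major) | C[Si](C)(C)O/C(=C\CSc1ccccc1)CC[C@@H]1O[C@@]1(C)CC[C@@H]1OC1(C)C | intermediate (not isolated)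
7 | (3S,5aS,6S,9aS)-2,2,5a-trimethyl-6-[(phenylsulfanyl)methyl]-3-(trimethylsilyloxy)octahydro-1-benzoxepin-7(2H)-one | O=C1CC[C@@H]2OC(C)(C)[C@@H](O[Si](C)(C)C)CC[C@@]2(C)[C@@H]1CSc1ccccc1 | intermediate (not isolated)
8 | (3S,5aS,6S,9aS)-3-hydroxy-2,2,5a-trimethyl-6-[(phenylsulfanyl)methyl]octahydro-1-benzoxepin-7(2H)-one | O=C1CC[C@@H]2OC(C)(C)[C@@H](O)CC[C@@]2(C)[C@@H]1CSc1ccccc1 | intermediate
9 | (3S,5aS,6S,9aS)-3-hydroxy-2,2,5a-trimethyl-6-[(phenylsulfinyl)methyl]octahydro-1-benzoxepin-7(2H)-one (both sulfur epimers) | O=C1CC[C@@H]2OC(C)(C)[C@@H](O)CC[C@@]2(C)[C@@H]1CS(=O)c1ccccc1 | intermediate (not isolated)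
10 | (3S,5aS,9aS)-3-hydroxy-2,2,5a-trimethyl-6-methylideneoctahydro-1-benzoxepin-7(2H)-one | O=C1CC[C@@H]2OC(C)(C)[C@@H](O)CC[C@@]2(C)C1=C | intermediate
11 | dialkoxide of (3S,5aS,7R,9aS)-2,2,5a,7-tetramethyl-6-methylidenedecahydro-1-benzoxepine-3,7-diol, drawn as the dilithium salt | C=C1[C@]2(C)CC[C@H]([O-])C(C)(C)O[C@H]2CC[C@@]1(C)[O-].[Li+].[Li+] | intermediate (not isolated)
12 | (3S,5aS,7R,9aS)-2,2,5a,7-tetramethyl-6-methylidenedecahydro-1-benzoxepine-3,7-diyl diacetate | C=C1[C@]2(C)CC[C@H](OC(C)=O)C(C)(C)O[C@H]2CC[C@@]1(C)OC(C)=O | intermediate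
13 | (3S,5aS,6S,7R,9aS)-6-[(1,3,2-benzodioxaborol-2-yl)methyl]-2,2,5a,7-tetramethyldecahydro-1-benzoxepine-3,7-diyl diacetate | c1ccc2OB(C[C@H]3[C@]4(C)CC[C@H](OC(C)=O)C(C)(C)O[C@H]4CC[C@@]3(C)OC(C)=O)Oc2c1 | intermediate (not isolated)
14 | catecholboron enolate of 15 (O-boryl enol ether between C-7 and C-6 of the ketone half) | O(B1Oc2ccccc2O1)C1=C(CC[C@H]3[C@]4(C)CC[C@H](OC(C)=O)C(C)(C)O[C@H]4CC[C@@]3(C)OC(C)=O)[C@]2(C)CC[C@H](O)C(C)(C)O[C@H]2CC1 | intermediate (not isolated)
15 | (3S,5aS,6S,7R,9aS)-6-{2-[(3S,5aS,6S,9aS)-3-hydroxy-2,2,5a-trimethyl-7-oxodecahydro-1-benzoxepin-6-yl]ethyl}-2,2,5a,7-tetramethyldecahydro-1-benzoxepine-3,7-diyl diacetate | O=C1CC[C@@H]2OC(C)(C)[C@@H](O)CC[C@@]2(C)[C@@H]1CC[C@H]1[C@]2(C)CC[C@H](OC(C)=O)C(C)(C)O[C@H]2CC[C@@]1(C)OC(C)=O | intermediate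
16 | (3S,5aS,6S,7R,9aS)-6-{2-[(3S,5aS,6R,9aS)-3-hydroxy-2,2,5a-trimethyl-7-methylidenedecahydro-1-benzoxepin-6-yl]ethyl}-2,2,5a,7-tetramethyldecahydro-1-benzoxepine-3,7-diyl diacetate | C=C1CC[C@@H]2OC(C)(C)[C@@H](O)CC[C@@]2(C)[C@@H]1CC[C@H]1[C@]2(C)CC[C@H](OC(C)=O)C(C)(C)O[C@H]2CC[C@@]1(C)OC(C)=O | target

**Totals**
Total step count: 8. Longest linear sequence: 8 (enone 10 is made once and used in steps 6 and 7).

**Three steps most likely to fail**

Step 4 (the proposed new cascade). The masked enone could be silylated back to the enone, the sulfide could intercept the epoxonium ion, or the cascade could stop after the oxepane. The fallback uses only known reaction types, sets out from 4 and returns at 10. MeMgBr converts 4 into the bis-epoxy methyl ketone F1. Horner–Wadsworth–Emmons reaction with triethyl phosphonoacetate/NaH gives the bis-epoxy (2E)-farnesoate ester F2; the 2Z isomer is harmless because that carbon becomes sp2 in 10. DIBAL-H at −78 °C gives the bis-epoxy farnesol F3, and Ac2O/pyridine gives the bis-epoxy farnesyl acetate F4. TMSOTf/DTBMP at −78 °C then runs the established alkene-terminated oxa-/carbacyclisation with loss of a methyl proton; after desilylation the bicyclic exo-methylene acetate F5 is separated from endocyclic isomers. Ozonolysis (O3, then Me2S) gives the β-acetoxy ketone F6, and DBU eliminates acetic acid to give 10.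

Step 7 (fragment union). The alkene of 12 is flanked by two fully substituted carbons, so hydroboration may be slow or less face-selective, and a radical chain between two valuable partners near 1:1 may be inefficient. The fallback sets out from 12 and returns at 15. Hydroboration with 9-BBN followed by NaBO3 gives the primary alcohol F7, and I2/PPh3/imidazole gives the primary iodide F8. A tin-free Giese addition of F8 to 10 [(Me3Si)3SiH, Et3B/air, toluene] gives 15 directly. This replaces the organoborane chain by an isolated, purifiable radical precursor whose C-6 configuration can be checked before the union.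

Step 8 (methylenation). The ketone is α-branched and hindered, and the titanium Lewis acid could ionise the tertiary acetate. The fallback sets out from 10 and returns at 16, moving the acetylation behind a plain Wittig reaction. TBSOTf/2,6-lutidine converts 10 into the silyl ether F9. Separately, MeLi/CeCl3 on 10 with aqueous quench gives the allylic diol F10. Hydroboration of F10 (excess catecholborane) and radical addition to F9 as in step 7 give the keto diol F11. Ph3P=CH2 (excess, THF, 60 °C) gives the methylidene diol F12. Ac2O/DMAP/Et3N at 50 °C acetylates the secondary and tertiary hydroxyls to give the silyl-protected target F13, and HF·pyridine gives 16.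

**Further compounds**
F1 | step 4 | 4-[(2S,3S)-3-{2-[(2S)-3,3-dimethyloxiran-2-yl]ethyl}-3-methyloxiran-2-yl]butan-2-one | CC(=O)CC[C@@H]1O[C@@]1(C)CC[C@@H]1OC1(C)C
F2 | step 4 | ethyl (2E)-5-[(2S,3S)-3-{2-[(2S)-3,3-dimethyloxiran-2-yl]ethyl}-3-methyloxiran-2-yl]-3-methylpent-2-enoate | CCOC(=O)/C=C(\C)CC[C@@H]1O[C@@]1(C)CC[C@@H]1OC1(C)C
F3 | step 4 | (2E)-5-[(2S,3S)-3-{2-[(2S)-3,3-dimethyloxiran-2-yl]ethyl}-3-methyloxiran-2-yl]-3-methylpent-2-en-1-ol | OC/C=C(\C)CC[C@@H]1O[C@@]1(C)CC[C@@H]1OC1(C)C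
F4 | step 4 | (2E)-5-[(2S,3S)-3-{2-[(2S)-3,3-dimethyloxiran-2-yl]ethyl}-3-methyloxiran-2-yl]-3-methylpent-2-en-1-yl acetate | CC(=O)OC/C=C(\C)CC[C@@H]1O[C@@]1(C)CC[C@@H]1OC1(C)C
F5 | step 4 | [(3S,5aS,6R,9aS)-3-hydroxy-2,2,5a-trimethyl-7-methylidenedecahydro-1-benzoxepin-6-yl]methyl acetate | C=C1CC[C@@H]2OC(C)(C)[C@@H](O)CC[C@@]2(C)[C@@H]1COC(C)=O
F6 | step 4 | [(3S,5aS,6R,9aS)-3-hydroxy-2,2,5a-trimethyl-7-oxodecahydro-1-benzoxepin-6-yl]methyl acetate | O=C1CC[C@@H]2OC(C)(C)[C@@H](O)CC[C@@]2(C)[C@@H]1COC(C)=O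
F7 | step 7 | (3S,5aS,6R,7R,9aS)-6-(hydroxymethyl)-2,2,5a,7-tetramethyldecahydro-1-benzoxepine-3,7-diyl diacetate | OC[C@H]1[C@]2(C)CC[C@H](OC(C)=O)C(C)(C)O[C@H]2CC[C@@]1(C)OC(C)=O
F8 | step 7 | (3S,5aS,6S,7R,9aS)-6-(iodomethyl)-2,2,5a,7-tetramethyldecahydro-1-benzoxepine-3,7-diyl diacetate | IC[C@H]1[C@]2(C)CC[C@H](OC(C)=O)C(C)(C)O[C@H]2CC[C@@]1(C)OC(C)=O
F9 | step 8 | (3S,5aS,9aS)-3-[(tert-butyldimethylsilyl)oxy]-2,2,5a-trimethyl-6-methylideneoctahydro-1-benzoxepin-7(2H)-one | O=C1CC[C@@H]2OC(C)(C)[C@@H](O[Si](C)(C)C(C)(C)C)CC[C@@]2(C)C1=C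
F10 | step 8 | (3S,5aS,7R,9aS)-2,2,5a,7-tetramethyl-6-methylidenedecahydro-1-benzoxepine-3,7-diol | C=C1[C@]2(C)CC[C@H](O)C(C)(C)O[C@H]2CC[C@@]1(C)O
F11 | step 8 | 15 lacking both acetyl groups and carrying a TBS ether on the C-3 hydroxyl of the ketone half | O=C1CC[C@@H]2OC(C)(C)[C@@H](O[Si](C)(C)C(C)(C)C)CC[C@@]2(C)[C@@H]1CC[C@H]1[C@]2(C)CC[C@H](O)C(C)(C)O[C@H]2CC[C@@]1(C)O
F12 | step 8 | 16 lacking both acetyl groups and carrying a TBS ether on the C-3 hydroxyl of the methylidene half | C=C1CC[C@@H]2OC(C)(C)[C@@H](O[Si](C)(C)C(C)(C)C)CC[C@@]2(C)[C@@H]1CC[C@H]1[C@]2(C)CC[C@H](O)C(C)(C)O[C@H]2CC[C@@]1(C)O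
F13 | step 8 | 16 carrying a TBS ether on its free C-3 hydroxyl | C=C1CC[C@@H]2OC(C)(C)[C@@H](O[Si](C)(C)C(C)(C)C)CC[C@@]2(C)[C@@H]1CC[C@H]1[C@]2(C)CC[C@H](OC(C)=O)C(C)(C)O[C@H]2CC[C@@]1(C)OC(C)=O
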